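Per hour, as a fraction of what stands in the flask: that was the unit I wanted for single product. The earlier runs show it both made and lost.

| flask | substrate | partner | temperature | remark | time |
|---|---|---|---|---|---|
| maple | 10 mM | 0.90 equiv | 55 °C | run made earlier |  |
| birch | 40 mM | 0.90 equiv | 66 °C | run made earlier |  |
| north-west | 20 mM | 0.900 equiv |  | at 50 °C until 30 h, from then on at 70 °C | 40 h |
| east | 20 mM | 0.900 equiv | 50 °C |  | 40 h |
| south | 20 mM | 0.900 equiv | 70 °C |  | 40 h |

| run | time / h | single product / % | substrate / % |
|---|---|---|---|
| maple | 2.50 | 6.0 | 92.3 |
| maple | 6.00 | 11.6 | 81.5 |
| maple | 15.0 | 21.3 | 65.7 |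
| maple | 30.0 | 26.3 | 51.5 |
| birch | 4.00 | 26.4 | 45.5 |
| birch | 6.00 | 24.4 | 40.6 |
| birch | 12.0 | 22.3 | 35.8 |
| birch | 15.0 | 22.1 | 36.0 |

(readings scatter by 1 percentage point)

1. which flask leads in amount of single product, in percent of the substrate charged ("all alike" within 1.5 percentage points) (north-west / east / south / all alike)
2. how much single product is there at the end, in percent of the substrate charged: north-west
3. how much single product is there at the end, in percent of the substrate charged: east
4. how much single product is there at the end, in percent of the substrate charged: south

- the numbers in the tables scatter by 1 percentage point (one standard deviation)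

I followed the runs in slow motion. In the first instants of the maple run, 77.9% of the substrate used at 2.50 h stood as single product, and I took that as the share of new substrate turnover reaching it.

In the middle of the hotter birch run, single product had already passed its highest reading, 26.4%, while substrate was still falling. By the end of birch, substrate read 35.8% and then 36.0%, so the making had nearly stopped, with partner, the limiting reagent, charged at 0.90 equiv.

From 6.00 h to 15.0 h, single product fell from 24.4% to 22.1%. Read as plain first-order decay, that gave 0.0110 h⁻¹. But that first answer ignored the feed, so I went round once more. The substrate lost in that window, times the share, had supplied 3.6 percentage points. Adding this back gave the hot-loss constant, the first-order fraction of single product lost per hour at 66 °C: 0.0262 h⁻¹. It is a reading and carries the scatter.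

I then reckoned for myself. For north-west I took maple's last reading as the level at the change, and the hot hours reduced it to 20.2%. For south I assumed birch's 24.4% was reached by about 12.0 h, at half the concentration, and decay from there left 11.7%. I took the south figure as an upper one, the constant having been read at 66 °C, cooler than south at 70 °C. The north-west figure was rougher, with errors pulling both ways: it left out the feed during the hot hours, and it used that same cooler constant. East stayed cool near 26.3%, so I expected east to lead, holding more than the other two.

The forecast named east and gave 24% for north-west, 25.8% for east and 23.5% for south, saying "South dies early".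

The flasks gave east as the leader, with north-west 19.8%, east 28.9% and south 5.69%.

    substrate + partner → single product (k = 0.00280 M⁻¹ s⁻¹, Ea = 71.0 kJ mol⁻¹)
    substrate + partner → other mono adduct (k = 0.00130 M⁻¹ s⁻¹, Ea = 88.0 kJ mol⁻¹)
    partner + single product → bis adduct (k = 0.00290 M⁻¹ s⁻¹, Ea = 78.0 kJ mol⁻¹)
    partner + other mono adduct → bis adduct (k = 0.00640 M⁻¹ s⁻¹, Ea = 64.0 kJ mol⁻¹)
    single product → over-reaction product (k = 1.30 × 10⁻⁵ s⁻¹, Ea = 119 kJ mol⁻¹)
    partner → decomposition product (k = 2.10 × 10⁻⁸ s⁻¹, Ea = 124 kJ mol⁻¹)
    (constants at 70 °C)

Without the loss of single product to over-reaction product, south ends at 29.3% instead of 5.69%, the largest single effect. My south figure of 11.7% stood above the 5.69% that south gave. On the neighbour, north-west read at 4.0 d, the constant takes 19.8% down to 4.55%, still a cooler flask's figure; that flask holds 1.51%.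

The data are calculated with made-up constants, and the scatter is random.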